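The numbers in the tables are simulated on assumed constants; noise was put on by code.

A small charge of solid substrate takes the highest percentage among the earlier runs, red's, yet the molar amount of target barely follows the loading: ochre holds 0.0354 M at 12.0 h and grey 0.0352 M. So we read dissolution as the rate-limiting step, with a supply rate S of 0.00295 M h⁻¹ from ochre.

| setting | ochre | grey | red | south | east | south-west | north | north-east |
|---|---|---|---|---|---|---|---|---|
| solid substrate | 0.096 M | 0.16 M | 0.050 M | 0.050 M | 0.15 M | 0.050 M | 0.10 M | 0.20 M |
| reagent | 1.1 equiv (in portions, 2) | 1.1 equiv (in portions, 2) | 1.6 equiv (in portions, 2) | 1.10 equiv (in portions, 2) | 1.70 equiv (in portions, 2) | 4.40 equiv (in portions, 2) | 3.30 equiv (in portions, 2) | 2.20 equiv (in portions, 2) |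
| remark | run made earlier; portions every 6.0 h | run made earlier; portions every 6.0 h | run made earlier; portions every 6.0 h | the portions of reagent follow each other after 6.0 h, the first at the start | the portions of reagent follow each other after 6.0 h, the first at the start | the portions of reagent follow each other after 1.5 h, the first at the start | the portions of reagent follow each other after 6.0 h, the first at the start | the portions of reagent follow each other after 2.0 h, the first at the start |
| time |  |  |  | 12 h | 12 h | 12 h | 12 h | 12 h |

| run | time / h | target / % | solid substrate / % |
|---|---|---|---|
| ochre | 3.00 | 9.3 | 89.6 |
| ochre | 6.00 | 17.8 | 82.0 |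
| ochre | 10.0 | 30.5 | 68.8 |
| ochre | 12.0 | 36.9 | 62.2 |
| grey | 1.50 | 2.7 | 96.9 |
| grey | 4.00 | 8.2 | 92.4 |
| grey | 8.00 | 14.8 | 85.6 |
| grey | 12.0 | 22.0 | 76.4 |
| red | 3.00 | 17.2 | 81.7 |
| red | 6.00 | 33.2 | 65.0 |
| red | 10.0 | 58.1 | 41.6 |
| red | 12.0 | 67.5 | 30.0 |

(scatter of a reading: 0.5 percentage points)

- the flasks put in order of amount of target, in percent of the solid substrate charged, best first, at 12 h (south / east / south-west / north / north-east)
- the amount of target, in percent of the solid substrate charged of the flask you put first, at 12 h
- the amount of target, in percent of the solid substrate charged of the flask you put last, at 12 h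

- amounts and yields of target count solid product too
- given per volume of solution although it is solid: solid substrate, solid product
- what was read earlier has a scatter of 0.5 percentage points, one standard deviation
- steps under discussion: dissolved substrate + reagent -> target; 2 reagent -> self-condensation product; solid product <-> target; solid substrate <-> dissolved substrate
- at the start none of the solid substrate is in solution
- what has only dissolved of solid substrate counts as not reacted

Target starts at S, and what slows it is the reagent balance, which has two outgoings: S itself and self-condensation, which goes with the square of the reagent level, constant K. Ochre's last stretch reads 0.00307 M h⁻¹ and red's, on portions of 0.0400 M, reads 0.00235 M h⁻¹, a factor of 0.797 on S. But one standard deviation of that gap is 3.83 × 10⁻⁴ M h⁻¹, so the gap of 7.22 × 10⁻⁴ M h⁻¹ stands inside two of them, and these readings do not show red falling by itself. We therefore simply assume that red's portion is nearly spent after 6.0 h, at a mean level of half the portion, which gives a rough figure of K = 9.29 L mol⁻¹ h⁻¹.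

Our carried quantity is the reach, the time for which a large addition can keep up with S before the squared loss has eaten it: about one and a half times the inverse root of S times K, or 9.06 h. Target is then S times the hours fed, over the charge. South-west is fed for 10.6 h and gives 62.3%; north-east is fed for 11.1 h and gives 16.3%. North and east have the reach past the end and give 35.4% and 23.6%. South's portion of 0.0275 M just misses the 0.0282 M one interval needs, so we commit to 69.0%, with south first.

The forecast differs: south-west > south > north > east > north-east, top 71%, low 17.8%, on the ground that “Reagent matters only when it runs low”.

The simulation gives south > south-west > north > east > north-east, top 63.6%, low 14.8%.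

    dissolved substrate + reagent → target (k = 746 L mol⁻¹ h⁻¹)
    2 reagent → self-condensation product (k = 6.32 L mol⁻¹ h⁻¹)
    solid product ⇌ target, rate k3*(cs3 - [target]) while solid is left; crystals form when [target] > cs3 (solubility = 8.10 mM, k = 15.2 h⁻¹)
    solid substrate ⇌ dissolved substrate, rate k4*(cs4 - [dissolved substrate]) while solid is left; crystals form when [dissolved substrate] > cs4 (solubility = 4.70 mM, k = 0.684 h⁻¹)

Target over S makes 10.8 h of feeding in south, against 9.23 h in south-west, where reagent stands at 0% at 12.0 h. On that count south-west's last addition fed for about 7.73 h, less than the reach.

South with 1.90 equiv has portions of 0.0475 M, and with the reach beyond 6.0 h it should be fed throughout, giving 70.8%; it computes to 68.8%.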